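The constants used here are made up; the flask was simulated.

The ratio I began with was chain growth against quenching, the two routes I weighed for free monomer: it adds to growing radical, or it meets protic impurity and ends as quenched substrate.

| setting | east | north | south | south-east |
|---|---|---|---|---|
| free monomer | 0.011 M | 0.011 M | 0.011 M (fed, over 10.0 min) | 0.011 M |
| protic impurity | 5.50 mM | 5.50 mM | 5.50 mM | 5.50 mM |
| initiator | 5 mol% | 5 mol% | 5 mol% | 5 mol% |
| remark | a single well-mixed tank run continuously and read at steady state, 20 min in it on average | one stirred flow tank at steady state, fed with the mixture as stated, mean residence time 200 min | a stirred flask in which free monomer is dosed at a steady rate over 10.0 min without added volume, worked up at 20 min | everything together in a closed stirred flask, run for 20 min |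
| time |  |  | 20 min | 20 min |

* the set-up with the highest amount of monomer in chains at the outlet or at the end, in percent of the free monomer put in ("none" if the first two lie within 2 percentage points) (east / north / south / south-east / none)
* amount of monomer in chains at the outlet or at the end, in percent of the free monomer put in, east
* amount of monomer in chains at the outlet or at the end, in percent of the free monomer put in, north
* amount of monomer in chains at the outlet or at the end, in percent of the free monomer put in, south
* amount of monomer in chains at the outlet or at the end, in percent of the free monomer put in, south-east

    initiator → 2 initiating radical (k1 = 1.1 × 10⁻⁴ /s)
    free monomer + initiating radical → growing radical + monomer in chains (k2 = 2.0 × 10⁵ /M/s)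
    free monomer + growing radical → monomer in chains + growing radical, rate k3*[growing radical]*[free monomer] (k3 = 8000 /M/s)
    2 growing radical → dead chain (k4 = 4 × 10⁶ /M/s)
    protic impurity + free monomer → quenched substrate (k5 = 0.085 /M/s)

Balancing radicals made from initiator as charged against their loss in pairs, I put c(growing radical) at 1.23 × 10⁻⁷ M. Free monomer then goes into chains with a pseudo-first-order constant of 9.84 × 10⁻⁴ /s and, with c(protic impurity) as charged, is quenched with one of 4.67 × 10⁻⁴ /s. Growth was faster by a factor of 2.11, so chains take 67.8% of what reacts.

I carried the drain constant, the sum of those two rates, 0.0871 /min; multiplied by a time, it counts turnovers of free monomer. A stirred tank with a constant drain keeps one part in one plus the count. North, at 200 min, got 17.4 turnovers and so kept 5.43% free, which gave 64.1% in chains. East, with 1.74 turnovers in 20 min, gave 43.1%, less than north, so north was my pick. But initiator has a half-life of 110 min by its own step alone, shorter than the north residence time, so I held the north count as a rough one.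

The forecast also named north, with 45% for east, 68.2% for north, 50% for south and 57.2% for south-east, and its north figure stood above mine. Its grounds were that “The 200 min tank wins on sheer residence time”.

The simulation put north first at 68.2%, ahead of south-east at 58.0%, south at 49.7% and east at 45.1%, as the forecast had it.

The north outlet still held 8.06% of its free monomer, more than my 5.43%. Read back through the tank rule, that is 11.4 turnovers against the 17.4 I counted. In south-east, a closed flask, each turnover at a constant drain cuts free monomer by the factor e instead. The same drain constant, 0.0871 /min, over 20 min gives 1.74 turnovers and leaves 17.5%, and the south-east reading was 20.7%.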